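Readings and results were generated by integration for an exercise; noise was put on by code.

In the west run you charged more L than in the north-west run, yet at 4.00 min the west run holds 0.195 M of X and the north-west run 0.192 M. In these two runs X reads as zero order in the L charge. The mean of the two readings gives the feed, 0.0484 M/min, the concentration of X made per minute while solid L lasts.

common to all: J 19 mM (held)
- north-west: L 0.45 M; run made earlier
- west: L 0.70 M; run made earlier
- flask: L 0.32 M; time 6.0 min

- north-west (time / min: X / %): 0.200: 1.7; 0.500: 5.6; 1.00: 9.9; 1.50: 15.9; 2.00: 20.4; 3.00: 30.8; 4.00: 42.7
- west (time / min: X / %): 0.200: 0.7; 0.500: 3.9; 1.00: 7.4; 1.50: 9.1; 2.00: 12.9; 3.00: 20.9; 4.00: 27.9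

(readings scatter by 0.5 percentage points)

1. amount of X at 6.0 min, in percent of the L charged
2. concentration of G in solution at 6.0 min, in percent of saturation

- solid, in amounts per volume of the solution: L
- at the start none of L is in solution
- at the start none of J is in solution
- G is what J becomes in solution

Take the time scales fastest first. The start-up is short in the north-west run: at 0.200 min that run holds 0.00765 M of X against 0.00968 M on the feed line, a gap smaller than the scatter of 0.00225 M. Then X climbs steadily in both runs through their last readings. Next comes the emptying of the charge, which in the asked flask reckons at 6.61 min on the feed, longer than the 6.0 min asked. So I expect solid L to last in that flask and X to reach 90.8%. No run shows G, so I give no figure for it.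

The forecast is lower on X: 85% (70% to 93%), with G at 98% of saturation (85% to 100%), since “solid L may run out and the rate fall”.

The flask gives 90.1% of X, with G at 99.2% of saturation.

    X → Z (k = 4.05 × 10⁻⁶ /s)
    2 G → D (k = 1.14 /M/s)
    E + G → X (k = 21.0 /M/s)
    E → Q (k = 0.00861 /s)
    L ⇌ E, rate k5*(cs5 - [E]) while solid is left; crystals form when [E] > cs5 (solubility = 0.0940 M, k = 0.00897 /s)
    J ⇌ G, rate k6*(csat - [G]) (kL = 10.5 /s)

This flask has not come to rest at 6.0 min: L still stands at 7.19%. Left ten times as long, the flask has L at 0% and X at 96.5%, a gain of 6.4 percentage points. Over that stretch Q goes from 1.96% to 2.13%, Z from 0.0653% to 1.34%, and D, made from G, from 0.146 M to 1.47 M.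

Now charge the neighbour flask with 1.3 M of L, for the same time. The feed gives 22.3% of that charge as X. The computed flask gives 22.2%, with 77% of its L still there.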